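**Retrosynthetic overview**
1. Numbering (guaiane): C1=C10 is the ring alkene (C10 carries methyl C14); C2, C3 are the CH2 groups and C4 the CH(CH3) (methyl C15) of the five-membered ring; C5 is the ring-fusion CH; C6, C9 are CH2; C7 is the CH bearing carbinol carbon C11; C8 is the CH–O.
2. Target ⇒ p-coumaric acid + diol (acylation at C8–O); the C8 hydroxyl ⇒ C8 ketone (reduction directed by the C11 hydroxyl).
3. Bicyclic ketone ⇒ open-chain acyl selenide in one radical cascade: C8–C9 closes the seven-membered ring first, then C4–C5 closes the five-membered ring and C15 becomes the methyl group.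
4. Enabling feature: the C1=C10 alkene lies between C9 and the allylic ring-fusion carbon C5, and C8 next to C9 carries oxygen. A C8 acyl radical adding to C9 of a C9=C10–C1=C5 diene gives an allyl radical C10–C1–C5, which bonds through C5 to a C4=C15 vinyl group tethered on C1 and leaves the alkene at C1=C10.
5. Cascade precursor ⇒ auxiliary-controlled alkylation (sets C7) of a 3-hydroxy-3-methylbutanoyl imide with a (Z)-dienyl bromide, made from hex-5-en-1-yne by hydroalumination–iodination and Suzuki coupling.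

Key step: step 10

Remark: compounds 1, 6, 9, 12 and 25 are taken as purchasable, and the chair-like closure models used for C4 and C5 in step 10 are assumed to hold for the stabilised allyl radical.

**Route**

Step 1
Reactants: 1 hex-5-en-1-yne
Product: 3 hept-6-en-2-yn-1-ol, via lithium hex-5-en-1-yn-1-ide 2 (not isolated)
Conditions: n-BuLi, THF, −78 °C; (CH2O)n, −78 °C to rt; H2O
Reagents that add atoms: paraformaldehyde (formaldehyde), C=O
Why: Deprotonation of the terminal alkyne and addition of the acetylide to formaldehyde (alkynylation of an aldehyde) gives the propargylic alcohol without forming a stereocentre.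

Step 2
Reactants: 3 hept-6-en-2-yn-1-ol
Product: 5 (2Z)-3-iodohepta-2,6-dien-1-ol, via sodium alkenylalanate 4 (not isolated)
Conditions: NaAlH2(OCH2CH2OCH3)2, THF, 0 °C to rt; then I2, −78 to 0 °C; aq. KNaC4H4O6
Reagents that add atoms: iodine, II
Why: Hydroxyl-directed trans-hydroalumination of the propargylic alcohol places aluminium on C3 in a five-membered alkoxyalanate, and iodinolysis with retention gives the Z alkenyl iodide (CH2OH cis to I), while the isolated terminal alkene is inert.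

Step 3
Reactants: 5 (2Z)-3-iodohepta-2,6-dien-1-ol; 6 4,4,5,5-tetramethyl-2-(prop-1-en-2-yl)-1,3,2-dioxaborolane
Product: 7 (2Z)-3-(prop-1-en-2-yl)hepta-2,6-dien-1-ol
Conditions: Pd(dppf)Cl2 (5 mol %), K2CO3, THF/H2O, 60 °C
Reagents that add atoms: none
Why: Suzuki–Miyaura coupling of the alkenyl iodide with the alkenylboronate proceeds with retention of alkene geometry, so CH2OH ends cis to the isopropenyl group, as the later seven-ring closure requires.

Step 4
Reactants: 7 (2Z)-3-(prop-1-en-2-yl)hepta-2,6-dien-1-ol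
Product: 8 (2Z)-1-bromo-3-(prop-1-en-2-yl)hepta-2,6-diene
Conditions: CBr4, PPh3, CH2Cl2, −20 to 0 °C
Reagents that add atoms: carbon tetrabromide, BrC(Br)(Br)Br
Why: Appel bromination of the primary allylic alcohol under neutral conditions proceeds by SN2 displacement at the primary carbon and should keep the Z diene intact (the bromide is used without storage).

Step 5
Reactants: 9 3-hydroxy-3-methylbutanoic acid
Product: 11 3-methyl-3-[(triethylsilyl)oxy]butanoic acid, via bis-silylated ester 10 (not isolated)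
Conditions: Et3SiOTf (2.3 equiv), 2,6-lutidine, CH2Cl2, 0 °C; then K2CO3, MeOH/H2O, 0 °C; aq. citric acid to pH 4
Reagents that add atoms: triethylsilyl trifluoromethanesulfonate, CC[Si](CC)(CC)OS(=O)(=O)C(F)(F)F
Why: Silylation of both hydroxyl functions followed by selective solvolysis of the labile silyl ester leaves the base-stable tertiary silyl ether (protecting-group chemistry).

Step 6
Reactants: 11 3-methyl-3-[(triethylsilyl)oxy]butanoic acid; 12 (4R)-4-benzyl-1,3-oxazolidin-2-one
Product: 14 (4R)-4-benzyl-3-{3-methyl-3-[(triethylsilyl)oxy]butanoyl}-1,3-oxazolidin-2-one, via mixed pivalic anhydride 13 (not isolated)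
Conditions: t-BuCOCl, Et3N, THF, −20 °C; then 12, LiCl, −20 °C to rt
Reagents that add atoms: none
Why: N-Acylation of the oxazolidinone through the mixed pivalic anhydride (LiCl/Et3N variant) occurs at the less shielded acyl group and gives the imide.

Step 7
Reactants: 14 (4R)-4-benzyl-3-{3-methyl-3-[(triethylsilyl)oxy]butanoyl}-1,3-oxazolidin-2-one; 8 (2Z)-1-bromo-3-(prop-1-en-2-yl)hepta-2,6-diene
Product: 16 (4R)-4-benzyl-3-{(2R,4Z)-5-(prop-1-en-2-yl)-2-[2-(triethylsilyloxy)propan-2-yl]nona-4,8-dienoyl}-1,3-oxazolidin-2-one, via sodium (Z)-enolate 15 (not isolated)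
Conditions: NaN(SiMe3)2, THF, −78 °C; then 8, −78 to −40 °C
Reagents that add atoms: none
Why: Evans asymmetric alkylation, in which the chelated (Z)-enolate is alkylated by the allylic bromide on the face opposite the benzyl group of the (R)-auxiliary, sets C7 (2R in the acyl chain, the 7S centre of the target).

Step 8
Reactants: 16 (4R)-4-benzyl-3-{(2R,4Z)-5-(prop-1-en-2-yl)-2-[2-(triethylsilyloxy)propan-2-yl]nona-4,8-dienoyl}-1,3-oxazolidin-2-one
Product: 17 (2R,4Z)-5-(prop-1-en-2-yl)-2-{2-[(triethylsilyl)oxy]propan-2-yl}nona-4,8-dienoic acid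
Conditions: LiOH, H2O2, THF/H2O, 0 °C; Na2SO3; aq. HCl to pH 3 at 0 °C
Reagents that add atoms: hydrogen peroxide (acting as lithium hydroperoxide), OO
Why: Hydroperoxide cleaves the exocyclic imide carbonyl selectively even in hindered imides (standard auxiliary removal) without epimerising the α-centre, and alkenes and silyl ether are inert.

Step 9
Reactants: 17 (2R,4Z)-5-(prop-1-en-2-yl)-2-{2-[(triethylsilyl)oxy]propan-2-yl}nona-4,8-dienoic acid
Product: 18 Se-phenyl (2R,4Z)-5-(prop-1-en-2-yl)-2-{2-[(triethylsilyl)oxy]propan-2-yl}nona-4,8-dieneselenoate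
Conditions: PhSeSePh, Bu3P, CH2Cl2, rt
Reagents that add atoms: diphenyl diselenide, c1ccccc1[Se][Se]c1ccccc1
Why: Redox condensation of the acid with the diselenide/phosphine pair gives the Se-phenyl selenoester (acyl radical precursor) under neutral conditions that leave the stereocentre, diene and silyl ether untouched.

Step 10
Reactants: 18 Se-phenyl (2R,4Z)-5-(prop-1-en-2-yl)-2-{2-[(triethylsilyl)oxy]propan-2-yl}nona-4,8-dieneselenoate
Product: 22 (3S,3aS,5R)-3,8-dimethyl-5-{2-[(triethylsilyl)oxy]propan-2-yl}-2,3,3a,4,5,7-hexahydroazulen-6(1H)-one, via acyl radical 19 (not isolated), via cycloheptenyl allyl radical 20 (not isolated), via bicyclic primary radical 21 (not isolated)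
Conditions: Bu3SnH (1.3 equiv, syringe pump over 8 h), AIBN (0.2 equiv), benzene, 80 °C, 3 mM
Reagents that add atoms: none
Why: Proposed new method: Bu3Sn• abstracts the PhSe group of 18 to give acyl radical 19, which adds to the CH2 terminus (C9) of the diene to close the seven-membered ring as allyl radical 20 (C10–C1–C5); the C5 end of 20 then adds to the internal carbon (C4) of the vinyl group tethered on C1, and the primary C15 radical 21 takes hydrogen from Bu3SnH, so the alkene is left at C1=C10 and C15 becomes the methyl group. The closest known reaction types are the 7-endo cyclisation of acyl radicals from acyl selenides onto 1,1-disubstituted alkenes, acyl radical polyene cascades and the 5-exo cyclisation of allylic radicals; joining them through an allyl radical relay across a diene is the new element. The seven-membered ring closes in the 7-endo-trig mode (C8–C9) and the five-membered ring in the 5-exo-trig mode (C4–C5). C5 is controlled by the existing C7 centre: in the chair-like cycloheptene that develops during the second closure the bulky silyloxypropyl group on C7 stays equatorial, which fixes the face of the allyl radical to which C4 bonds (H5 cis to H7, 5S). C4 is controlled by the chair-like 5-exo transition state, which places the incipient C15 methyl cis to C6 on the new ring (1,5-cis preference of hexenyl radical closures, 4S). The step needs attack of 19 at C9 and not at C10 or C1 (the C10 methyl blocks 6-exo attack and only C9 attack gives a stabilised allyl radical), bonding of 20 through C5 and not through the fully substituted C10 end (steric bias, and only the C5 mode gives the tetrasubstituted alkene), and cyclisation faster than CO loss or hydrogen transfer (high dilution, slow stannane addition).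

Step 11
Reactants: 22 (3S,3aS,5R)-3,8-dimethyl-5-{2-[(triethylsilyl)oxy]propan-2-yl}-2,3,3a,4,5,7-hexahydroazulen-6(1H)-one
Product: 23 (3S,3aS,5R)-5-(2-hydroxypropan-2-yl)-3,8-dimethyl-2,3,3a,4,5,7-hexahydroazulen-6(1H)-one
Conditions: HF·pyridine, THF, 0 °C
Reagents that add atoms: none
Why: Fluoride cleavage of the tertiary triethylsilyl ether under mildly acidic, non-basic conditions should avoid retro-aldol loss of acetone from the β-hydroxy ketone, epimerisation at C7 and migration of the β,γ-alkene.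

Step 12
Reactants: 23 (3S,3aS,5R)-5-(2-hydroxypropan-2-yl)-3,8-dimethyl-2,3,3a,4,5,7-hexahydroazulen-6(1H)-one
Product: 24 (3S,3aS,5S,6S)-5-(2-hydroxypropan-2-yl)-3,8-dimethyl-1,2,3,3a,4,5,6,7-octahydroazulen-6-ol
Conditions: Me4NBH(OAc)3, MeCN/AcOH (1:1), −30 °C
Reagents that add atoms: none
Why: Hydroxyl-directed reduction (Evans–Saksena type), in which hydride is delivered intramolecularly from the alkoxyborohydride formed at the C11 hydroxyl to the carbonyl face syn to the C7 side chain, should place the new C8 hydroxyl trans to that side chain (8S, equatorial).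

Step 13
Reactants: 25 (2E)-3-(4-hydroxyphenyl)prop-2-enoic acid (p-coumaric acid)
Product: 27 (2E)-3-{4-[(tert-butyldimethylsilyl)oxy]phenyl}prop-2-enoic acid, via bis-silylated coumarate 26 (not isolated)
Conditions: t-BuMe2SiCl (2.5 equiv), imidazole, DMF, rt; then AcOH, THF/H2O, rt
Reagents that add atoms: tert-butyldimethylsilyl chloride, CC(C)(C)[Si](C)(C)Cl
Why: Bis-silylation followed by mild acidic hydrolysis of the labile silyl ester leaves the aryl silyl ether and frees the acid (protecting-group chemistry).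

Step 14
Reactants: 24 (3S,3aS,5S,6S)-5-(2-hydroxypropan-2-yl)-3,8-dimethyl-1,2,3,3a,4,5,6,7-octahydroazulen-6-ol; 27 (2E)-3-{4-[(tert-butyldimethylsilyl)oxy]phenyl}prop-2-enoic acid
Product: 28 (3S,3aS,5S,6S)-5-(2-hydroxypropan-2-yl)-3,8-dimethyl-1,2,3,3a,4,5,6,7-octahydroazulen-6-yl (2E)-3-{4-[(tert-butyldimethylsilyl)oxy]phenyl}prop-2-enoate
Conditions: EDC·HCl, DMAP, CH2Cl2, 0 °C to rt
Reagents that add atoms: none
Why: Steglich esterification should acylate the secondary C8 hydroxyl selectively because the tertiary C11 hydroxyl is too hindered, and the C8 configuration is kept since the C–O bond is not broken.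

Step 15
Reactants: 28 (3S,3aS,5S,6S)-5-(2-hydroxypropan-2-yl)-3,8-dimethyl-1,2,3,3a,4,5,6,7-octahydroazulen-6-yl (2E)-3-{4-[(tert-butyldimethylsilyl)oxy]phenyl}prop-2-enoate
Product: 29 (3S,3aS,5S,6S)-5-(2-hydroxypropan-2-yl)-3,8-dimethyl-1,2,3,3a,4,5,6,7-octahydroazulen-6-yl (2E)-3-(4-hydroxyphenyl)prop-2-enoate (CNP0403230.1)
Conditions: Bu4NF, AcOH, THF, 0 °C
Reagents that add atoms: none
Why: Fluoride cleaves the aryl silyl ether rapidly, and buffering with acetic acid should prevent phenoxide-mediated cleavage of the cinnamate ester while the tertiary alcohol and the alkenes are untouched.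

**Compound list**
1 | hex-5-en-1-yne | C#CCCC=C | starting material
2 | lithium hex-5-en-1-yn-1-ide | [Li]C#CCCC=C | intermediate
3 | hept-6-en-2-yn-1-ol | OCC#CCCC=C | intermediate
4 | sodium 3-(but-3-en-1-yl)-2,2-bis(2-methoxyethoxy)-2,5-dihydro-1,2-oxaluminol-2-uide (alkenylalanate) | [Na+].C=CCCC1=CCO[Al-]1(OCCOC)OCCOC | intermediate
5 | (2Z)-3-iodohepta-2,6-dien-1-ol | OC/C=C(\I)CCC=C | intermediate
6 | 4,4,5,5-tetramethyl-2-(prop-1-en-2-yl)-1,3,2-dioxaborolane | CC(=C)B1OC(C)(C)C(C)(C)O1 | starting material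
7 | (2Z)-3-(prop-1-en-2-yl)hepta-2,6-dien-1-ol | OC/C=C(\C(C)=C)CCC=C | intermediate
8 | (2Z)-1-bromo-3-(prop-1-en-2-yl)hepta-2,6-diene | BrC/C=C(\C(C)=C)CCC=C | intermediate
9 | 3-hydroxy-3-methylbutanoic acid | CC(C)(O)CC(=O)O | starting material
10 | triethylsilyl 3-methyl-3-[(triethylsilyl)oxy]butanoate | CC[Si](CC)(CC)OC(C)(C)CC(=O)O[Si](CC)(CC)CC | intermediate
11 | 3-methyl-3-[(triethylsilyl)oxy]butanoic acid | CC[Si](CC)(CC)OC(C)(C)CC(=O)O | intermediate
12 | (4R)-4-benzyl-1,3-oxazolidin-2-one | O=C1N[C@H](Cc2ccccc2)CO1 | starting material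
13 | 2,2-dimethylpropanoic 3-methyl-3-[(triethylsilyl)oxy]butanoic anhydride | CC[Si](CC)(CC)OC(C)(C)CC(=O)OC(=O)C(C)(C)C | intermediate
14 | (4R)-4-benzyl-3-{3-methyl-3-[(triethylsilyl)oxy]butanoyl}-1,3-oxazolidin-2-one | CC[Si](CC)(CC)OC(C)(C)CC(=O)N1[C@H](Cc2ccccc2)COC1=O | intermediate
15 | sodium (1Z)-1-[(4R)-4-benzyl-2-oxo-1,3-oxazolidin-3-yl]-3-methyl-3-[(triethylsilyl)oxy]but-1-en-1-olate | CC[Si](CC)(CC)OC(C)(C)/C=C(\[O-])N1[C@H](Cc2ccccc2)COC1=O.[Na+] | intermediate
16 | (4R)-4-benzyl-3-{(2R,4Z)-5-(prop-1-en-2-yl)-2-[2-(triethylsilyloxy)propan-2-yl]nona-4,8-dienoyl}-1,3-oxazolidin-2-one | C=C(C)/C(CCC=C)=C\C[C@H](C(C)(C)O[Si](CC)(CC)CC)C(=O)N1[C@H](Cc2ccccc2)COC1=O | intermediate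
17 | (2R,4Z)-5-(prop-1-en-2-yl)-2-{2-[(triethylsilyl)oxy]propan-2-yl}nona-4,8-dienoic acid | C=C(C)/C(CCC=C)=C\C[C@H](C(C)(C)O[Si](CC)(CC)CC)C(=O)O | intermediate
18 | Se-phenyl (2R,4Z)-5-(prop-1-en-2-yl)-2-{2-[(triethylsilyl)oxy]propan-2-yl}nona-4,8-dieneselenoate | C=C(C)/C(CCC=C)=C\C[C@H](C(C)(C)O[Si](CC)(CC)CC)C(=O)[Se]c1ccccc1 | intermediate
19 | (2R,4Z)-5-(prop-1-en-2-yl)-2-{2-[(triethylsilyl)oxy]propan-2-yl}nona-4,8-dienoyl radical | C=C(C)/C(CCC=C)=C\C[C@H](C(C)(C)O[Si](CC)(CC)CC)[C]=O | intermediate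
20 | (6R)-2-(but-3-en-1-yl)-3-methyl-5-oxo-6-{2-[(triethylsilyl)oxy]propan-2-yl}cyclohept-2-en-1-yl radical (allyl radical, one resonance form) | CC1=C(CCC=C)[CH]C[C@H](C(C)(C)O[Si](CC)(CC)CC)C(=O)C1 | intermediate
21 | [(3S,3aS,5R)-8-methyl-6-oxo-5-{2-[(triethylsilyl)oxy]propan-2-yl}-1,2,3,3a,4,5,6,7-octahydroazulen-3-yl]methyl radical | CC1=C2CC[C@H]([CH2])[C@@H]2C[C@H](C(C)(C)O[Si](CC)(CC)CC)C(=O)C1 | intermediate
22 | (3S,3aS,5R)-3,8-dimethyl-5-{2-[(triethylsilyl)oxy]propan-2-yl}-2,3,3a,4,5,7-hexahydroazulen-6(1H)-one | CC1=C2CC[C@H](C)[C@@H]2C[C@H](C(C)(C)O[Si](CC)(CC)CC)C(=O)C1 | intermediate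
23 | (3S,3aS,5R)-5-(2-hydroxypropan-2-yl)-3,8-dimethyl-2,3,3a,4,5,7-hexahydroazulen-6(1H)-one | CC1=C2CC[C@H](C)[C@@H]2C[C@H](C(C)(C)O)C(=O)C1 | intermediate
24 | (3S,3aS,5S,6S)-5-(2-hydroxypropan-2-yl)-3,8-dimethyl-1,2,3,3a,4,5,6,7-octahydroazulen-6-ol | CC1=C2CC[C@H](C)[C@@H]2C[C@H](C(C)(C)O)[C@@H](O)C1 | intermediate
25 | (2E)-3-(4-hydroxyphenyl)prop-2-enoic acid | OC(=O)/C=C/c1ccc(O)cc1 | starting material
26 | tert-butyldimethylsilyl (2E)-3-{4-[(tert-butyldimethylsilyl)oxy]phenyl}prop-2-enoate | CC(C)(C)[Si](C)(C)OC(=O)/C=C/c1ccc(O[Si](C)(C)C(C)(C)C)cc1 | intermediate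
27 | (2E)-3-{4-[(tert-butyldimethylsilyl)oxy]phenyl}prop-2-enoic acid | OC(=O)/C=C/c1ccc(O[Si](C)(C)C(C)(C)C)cc1 | intermediate
28 | (3S,3aS,5S,6S)-5-(2-hydroxypropan-2-yl)-3,8-dimethyl-1,2,3,3a,4,5,6,7-octahydroazulen-6-yl (2E)-3-{4-[(tert-butyldimethylsilyl)oxy]phenyl}prop-2-enoate | CC1=C2CC[C@H](C)[C@@H]2C[C@H](C(C)(C)O)[C@@H](OC(=O)/C=C/c2ccc(O[Si](C)(C)C(C)(C)C)cc2)C1 | intermediate
29 | (3S,3aS,5S,6S)-5-(2-hydroxypropan-2-yl)-3,8-dimethyl-1,2,3,3a,4,5,6,7-octahydroazulen-6-yl (2E)-3-(4-hydroxyphenyl)prop-2-enoate | CC1=C2CC[C@H](C)[C@@H]2C[C@H](C(C)(C)O)[C@@H](OC(=O)/C=C/c2ccc(O)cc2)C1 | target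

**Count**
Total step count: 15. Longest linear sequence: 12 steps (steps 1–4, 7–12, 14, 15).

**Steps most likely to fail**

1. Step 10 (the proposed cascade). The acyl radical may lose CO or be reduced before the seven-membered ring closes, the allyl radical may take hydrogen or bond through its C10 end before the five-membered ring closes, and facial control at C4 may be poor. Fallback, setting out from acid 17 and returning at ketone 22: the two ring closures are separated and the first is made ionic. Acid 17 is converted with oxalyl chloride into (2R,4Z)-5-(prop-1-en-2-yl)-2-{2-[(triethylsilyl)oxy]propan-2-yl}nona-4,8-dienoyl chloride F1. SnCl4 in CH2Cl2 at −78 °C then effects the known intramolecular acylation of the diene terminus (acylium–alkene cyclisation), and chloride captures the allyl cation to give (2R)-5-(but-3-en-1-yl)-4-chloro-6-methyl-2-{2-[(triethylsilyl)oxy]propan-2-yl}cyclohept-5-en-1-one F2 (allylic chloride, C–Cl epimers). Bu3SnH/AIBN generates allyl radical 20 from F2 without an acyl radical stage, and its known 5-exo allylic-radical cyclisation onto the vinyl group forms the C4–C5 bond and gives 22.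

2. Step 7. The enolate carbon sits next to a fully substituted carbon, so alkylation may be slow enough for enolate decomposition or β-elimination of the silyloxy group to compete. Fallback, setting out from bromide 8 and returning at acid 17: the C7–C11 bond is made by acylation instead of the C7–C6 bond by alkylation. Bromide 8 alkylates LiCH2CO2Li to give (4Z)-5-(prop-1-en-2-yl)nona-4,8-dienoic acid F3. Mixed-anhydride acylation of (4S)-4-benzyl-1,3-oxazolidin-2-one gives (4S)-4-benzyl-3-[(4Z)-5-(prop-1-en-2-yl)nona-4,8-dienoyl]-1,3-oxazolidin-2-one F4. C-Acylation of its sodium enolate with acetyl chloride (anti to the benzyl group) gives the configurationally stable β-keto imide (4S)-3-[(2R,4Z)-2-acetyl-5-(prop-1-en-2-yl)nona-4,8-dienoyl]-4-benzyl-1,3-oxazolidin-2-one F5. MeMgBr/CeCl3 adds to the ketone to give (4S)-4-benzyl-3-[(2R,4Z)-2-(2-hydroxypropan-2-yl)-5-(prop-1-en-2-yl)nona-4,8-dienoyl]-1,3-oxazolidin-2-one F6. Et3SiOTf/2,6-lutidine gives (4S)-4-benzyl-3-{(2R,4Z)-5-(prop-1-en-2-yl)-2-[2-(triethylsilyloxy)propan-2-yl]nona-4,8-dienoyl}-1,3-oxazolidin-2-one F7, and LiOH/H2O2 releases 17.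

3. Step 12. Exchange of the hindered tertiary hydroxyl onto boron may be slow, so undirected reduction, retro-aldol cleavage or C7 epimerisation of 23 may erode the C8 selectivity. Fallback, setting out from ketone 22 and returning at target 29: the C8 centre is set by steric approach control followed by inversion. LiBH(s-Bu)3 attacks 22 anti to the C7 side chain to give (3S,3aS,5S,6R)-3,8-dimethyl-5-{2-[(triethylsilyl)oxy]propan-2-yl}-1,2,3,3a,4,5,6,7-octahydroazulen-6-ol F8. Mitsunobu esterification with acid 27 (PPh3, diisopropyl azodicarboxylate) inverts C8 to give (3S,3aS,5S,6S)-3,8-dimethyl-5-{2-[(triethylsilyl)oxy]propan-2-yl}-1,2,3,3a,4,5,6,7-octahydroazulen-6-yl (2E)-3-{4-[(tert-butyldimethylsilyl)oxy]phenyl}prop-2-enoate F9. HF·pyridine removes both silyl groups to give 29.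

**Further compounds**
F1 | step 10 | (2R,4Z)-5-(prop-1-en-2-yl)-2-{2-[(triethylsilyl)oxy]propan-2-yl}nona-4,8-dienoyl chloride | C=C(C)/C(CCC=C)=C\C[C@H](C(C)(C)O[Si](CC)(CC)CC)C(Cl)=O
F2 | step 10 | (2R)-5-(but-3-en-1-yl)-4-chloro-6-methyl-2-{2-[(triethylsilyl)oxy]propan-2-yl}cyclohept-5-en-1-one | CC1=C(CCC=C)C(Cl)C[C@H](C(C)(C)O[Si](CC)(CC)CC)C(=O)C1
F3 | step 7 | (4Z)-5-(prop-1-en-2-yl)nona-4,8-dienoic acid | C=C(C)/C(CCC=C)=C\CCC(=O)O
F4 | step 7 | (4S)-4-benzyl-3-[(4Z)-5-(prop-1-en-2-yl)nona-4,8-dienoyl]-1,3-oxazolidin-2-one | C=C(C)/C(CCC=C)=C\CCC(=O)N1[C@@H](Cc2ccccc2)COC1=O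
F5 | step 7 | (4S)-3-[(2R,4Z)-2-acetyl-5-(prop-1-en-2-yl)nona-4,8-dienoyl]-4-benzyl-1,3-oxazolidin-2-one | C=C(C)/C(CCC=C)=C\C[C@H](C(C)=O)C(=O)N1[C@@H](Cc2ccccc2)COC1=O
F6 | step 7 | (4S)-4-benzyl-3-[(2R,4Z)-2-(2-hydroxypropan-2-yl)-5-(prop-1-en-2-yl)nona-4,8-dienoyl]-1,3-oxazolidin-2-one | C=C(C)/C(CCC=C)=C\C[C@H](C(C)(C)O)C(=O)N1[C@@H](Cc2ccccc2)COC1=O
F7 | step 7 | (4S)-4-benzyl-3-{(2R,4Z)-5-(prop-1-en-2-yl)-2-[2-(triethylsilyloxy)propan-2-yl]nona-4,8-dienoyl}-1,3-oxazolidin-2-one | C=C(C)/C(CCC=C)=C\C[C@H](C(C)(C)O[Si](CC)(CC)CC)C(=O)N1[C@@H](Cc2ccccc2)COC1=O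
F8 | step 12 | (3S,3aS,5S,6R)-3,8-dimethyl-5-{2-[(triethylsilyl)oxy]propan-2-yl}-1,2,3,3a,4,5,6,7-octahydroazulen-6-ol | CC1=C2CC[C@H](C)[C@@H]2C[C@H](C(C)(C)O[Si](CC)(CC)CC)[C@H](O)C1
F9 | step 12 | (3S,3aS,5S,6S)-3,8-dimethyl-5-{2-[(triethylsilyl)oxy]propan-2-yl}-1,2,3,3a,4,5,6,7-octahydroazulen-6-yl (2E)-3-{4-[(tert-butyldimethylsilyl)oxy]phenyl}prop-2-enoate | CC1=C2CC[C@H](C)[C@@H]2C[C@H](C(C)(C)O[Si](CC)(CC)CC)[C@@H](OC(=O)/C=C/c2ccc(O[Si](C)(C)C(C)(C)C)cc2)C1
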